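At late times the north-east flask stands still: from 2.00 h to 25.0 h its target readings average 66.4%, and its solid substrate readings average 1.40%, against a scatter of 1.5 percentage points.

| setting | north-east | south | flask |
|---|---|---|---|
| solid substrate | 0.013 M | 0.013 M | 0.013 M |
| coupling partner | 1.05 equiv | 0.53 equiv | 1.05 equiv |
| remark | the very flask that is asked about, followed so far | run made earlier |  |
| time |  |  | 40 h |

| run | time / h | target / % | solid substrate / % |
|---|---|---|---|
| north-east | 2.00 | 65 | 1 |
| north-east | 4.00 | 67 | 1 |
| north-east | 6.00 | 67 | 3 |
| north-east | 12.0 | 66 | 2 |
| north-east | 25.0 | 67 | 0 |
| south | 1.00 | 70 | 3 |
| south | 2.50 | 77 | 0 |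
| south | 3.00 | 80 | 3 |
| south | 5.00 | 80 | 2 |
| south | 6.00 | 80 | 1 |

(scatter of a reading: 1.5 percentage points)

- noon: at 40 h take out 90% of the target then present, then wait 12 h
- dawn: change nothing and wait 12 h more
- dusk: at 40 h add coupling partner, 50.0% of the amount charged, then wait 12 h

- solid, in amounts per volume of the solution: solid substrate
- target that was removed still counts
- at the start none of the solid substrate is in solution
- additions bring no volume worth counting

1. target, in percent of the solid substrate first charged, at 40 h
2. the option that brings most further target ("none" if no option brings more than 2 percentage points) (noon / dawn / dusk / none)
3. target present, with what was taken out counted in, in percent of the solid substrate first charged, after dawn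
4. target present, with what was taken out counted in, in percent of the solid substrate first charged, after dusk

The south flask, charged with 0.53 equiv of coupling partner, levels off from 3.00 h at 80.0%, more target than the north-east flask on less partner. Call the share not found as target, divided by the target, the split ratio: 0.506 in the north-east flask, 0.250 in the south flask. In powers of ten, the split ratio climbs 0.306 of a decade while the partner charge climbs 0.297, a slope of 1.03. So the loss looks first order in partner, competing with a partner-free route to target. The split ratio per equivalent of partner, averaged over both runs, is the split constant, a selectivity factor: 0.477. The target share then reckons as one over one plus split constant times equivalents, which at 1.05 equiv gives 66.6%.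

The weak link is the solid substrate, whose mean reading is not clearly zero. Taken as real, that residue yields 0.93 points of target, less than the margin of 2 points. Neither run shows an addition or a removal, so a reversible link between target and the loss stays untested, and this reckoning commits to a split made during consumption: 66.6% after dawn and after dusk, and no useful option.

The forecast, on “a kinetic partition fixed while substrate was being consumed”, gives 66.6% at 40 h, 66.6% after dawn, 66.6% after dusk, and best option none.

The simulated flask gives 67.6% at 40 h, 67.6% after dawn, 67.6% after dusk, and best option none.

    coupling partner + intermediate B → side product C (k = 2.40 M⁻¹ min⁻¹)
    solid substrate ⇌ starting material, rate k2*(cs2 - [starting material]) while solid is left; crystals form when [starting material] > cs2 (solubility = 6.90 mM, k = 0.770 min⁻¹)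
    starting material → target (k = 0.0360 min⁻¹)
    starting material + coupling partner → side product A (k = 1.40 M⁻¹ min⁻¹)
    coupling partner + intermediate A → intermediate B (k = 24.0 M⁻¹ min⁻¹)
    starting material ⇌ intermediate A (K = 16.0, k = 0.00130 min⁻¹)
    coupling partner + intermediate A → side product B (k = 1.50 M⁻¹ min⁻¹)

At 0.0484 h in this flask, starting material has a shorter half-life by the step to target alone, 0.32 h, than by the step with coupling partner to side product A, 0.61 h, and at that moment the two half-lives stand in a ratio of 0.525. At 2.60 equiv of coupling partner the split constant gives 44.6% target, and that simulated neighbour flask holds 45.3% target beside 53.0% side product A.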